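**Plan**
Cuts: first the two ester C–O bonds (O9–acyl, O10–acyl), then both CH2O arms back to carbonyl carbons (C9 as methyl ester, C10 as aryl lactone), last the C8–C10 bond by undoing a 1,2-acyl shift, which leads to a chromane-2,3,4-trione.
Feature used: the aryl ring, the phenol oxygen, the carbinol carbon C8 and its arms C9 and C10 are the benzo ring, O1, C4, C3 and C2 of 4-hydroxy-7-methylcoumarin once C2 has moved from C3 to C4.
Forward: the pyranone ring is oxidised at C3 (diazo transfer, then oxygen transfer), contracted to the five-membered lactone, opened by reduction (phenol and C10–OH), the ester is reduced (C9–OH), and the arms are acylated one after the other.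
Stereochemistry: C8 comes from the ring contraction under a chiral Cu(OTf)2/bis(oxazoline) catalyst and is kept because the two arms are never equivalent afterwards; the acyl stereocentre is bought as (S)-2-methylbutanoic acid.

Key step: step 3

Labels: C8 is the carbinol carbon, C9 the arm that ends as the 2-methylbutanoate, C10 the arm that ends as the isobutyrate; O8, O9 and O10 are their oxygens.
Ligand: the tert-butyl bis(oxazoline) is used as the enantiomer that gives the (3S)-benzofuranone; a first run settles the choice and nothing else depends on it.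

Step 1
Reactants: 1 4-hydroxy-7-methylcoumarin
Product: 2 3-diazo-7-methylchromane-2,4-dione
Conditions: 4-acetamidobenzenesulfonyl azide (1.1 equiv), Et3N (1.2 equiv), MeCN, 0 °C → rt
Reagents that add atoms: 4-acetamidobenzenesulfonyl azide (p-ABSA), CC(=O)Nc1ccc(cc1)S(=O)(=O)N=[N+]=[N-]
Why: Regitz diazo transfer, routine for 4-hydroxycoumarins: the triethylammonium enolate of the cyclic β-keto lactone attacks the terminal azide nitrogen through C3 and the triazene collapses to the 2-diazo-1,3-dicarbonyl compound and the sulfonamide.

Step 2
Reactants: 2 3-diazo-7-methylchromane-2,4-dione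
Product: 3 7-methylchromane-2,3,4-trione
Conditions: dimethyldioxirane (1.5 equiv, acetone solution dried over MgSO4), 0 °C → rt; evaporation, toluene azeotrope, storage over P2O5 under argon
Reagents that add atoms: dimethyldioxirane, CC1(C)OO1
Why: Oxygen-atom transfer from a dioxirane to the diazo carbon of a 2-diazo-1,3-dicarbonyl compound with loss of N2 is an established neutral route to vicinal tricarbonyls, and since acetone is the only other product the moisture-sensitive trione is obtained by evaporation without aqueous work-up, so that hydration of the central carbonyl is avoided.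

Step 3
Reactants: 3 7-methylchromane-2,3,4-trione; 4 methanol
Product: 6 methyl (3S)-3-hydroxy-6-methyl-2-oxo-2,3-dihydro-1-benzofuran-3-carboxylate, via C3 methyl hemiketal 5 (not isolated)
Conditions: Cu(OTf)2 (10 mol %), 2,2'-(propane-2,2-diyl)bis(4-tert-butyl-4,5-dihydro-1,3-oxazole) (12 mol %; ligand enantiomer chosen for the 3S configuration of 6), 4 Å MS, CH2Cl2, −20 °C; MeOH (1.05 equiv) by syringe pump; short silica plug, alcohol-free eluent
Reagents that add atoms: none
Why: Proposed new method: methanol adds to the central, most electrophilic C3 carbonyl of 3 to give hemiketal 5, whose hydroxyl and the neighbouring C4 ketone bind the divalent copper bis(oxazoline) complex as a five-membered chelate; the hemiketal oxygen then folds down to the methyl ester carbonyl while the lactone acyl carbon C2 moves from C3 to C4, which forms the C8–C10 bond of the target and turns the C4 ketone into the tertiary alkoxide. The closest known reaction is the Cu(OTf)2/bis(oxazoline)-catalysed enantioselective benzilic ester rearrangement of acyclic 2,3-diketo esters with alcohols, which also runs by a 1,2-ester shift, whereas a cyclic trione with ring contraction has not been shown (the classical relative is the contraction of alloxan to alloxanic acid). The five-membered lactone is closed by this 1,2-acyl shift inside the existing six-membered ring, through a three-centre transition state and not by an end-to-end cyclisation. The one new stereocentre, C3 of 6, is defined by the face of the C4 ketone that accepts the migrating carbon and is controlled by the tert-butyl groups of the ligand around the chelate. The step needs attack of methanol at C3 instead of the lactone carbonyl and migration towards C4; the first follows from the electrophilicity of the central carbonyl of a vicinal trione, the second from the two-point chelation, and a shift of the aryl carbon from a C4 hemiketal would end in the same constitution. Methanolysis of the aryl lactone before or after the shift would lead to an achiral dimethyl hydroxymalonate and from there back to racemic 6, hence one equivalent of methanol, slow addition, sieves and an alcohol-free work-up.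

Step 4
Reactants: 6 methyl (3S)-3-hydroxy-6-methyl-2-oxo-2,3-dihydro-1-benzofuran-3-carboxylate
Product: 8 methyl (2R)-2,3-dihydroxy-2-(2-hydroxy-4-methylphenyl)propanoate, via hydroxy aldehyde 7 (not isolated)
Conditions: NaBH4 (1.5 equiv), DME, −10 → 0 °C; pH 7 phosphate buffer; crude product taken on at once
Reagents that add atoms: none
Why: Chemoselective borohydride reduction of an aryl ester: the strained phenolic lactone is far more electrophilic than the methyl ester, hydride addition and loss of the phenoxide give aldehyde 7, which is reduced at once, and the aprotic solvent excludes alcoholysis of the lactone; the quaternary centre is untouched and only its descriptor changes.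

Step 5
Reactants: 8 methyl (2R)-2,3-dihydroxy-2-(2-hydroxy-4-methylphenyl)propanoate
Product: 9 methyl (2R)-3-[(tert-butyldimethylsilyl)oxy]-2-{2-[(tert-butyldimethylsilyl)oxy]-4-methylphenyl}-2-hydroxypropanoate
Conditions: TBSCl (2.4 equiv), imidazole (5 equiv), DMF, 0 °C → rt
Reagents that add atoms: tert-butyldimethylsilyl chloride (TBSCl), CC(C)(C)[Si](C)(C)Cl
Why: Silylation under Corey conditions takes the phenol and the primary alcohol but not the hindered tertiary carbinol, and capping the phenol at once prevents its lactonisation onto the methyl ester.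

Step 6
Reactants: 9 methyl (2R)-3-[(tert-butyldimethylsilyl)oxy]-2-{2-[(tert-butyldimethylsilyl)oxy]-4-methylphenyl}-2-hydroxypropanoate
Product: 11 (2S)-3-[(tert-butyldimethylsilyl)oxy]-2-{2-[(tert-butyldimethylsilyl)oxy]-4-methylphenyl}propane-1,2-diol, via silyloxy aldehyde 10 (not isolated)
Conditions: i-Bu2AlH (4 equiv), CH2Cl2, −78 → 0 °C; aq. KNaC4H4O6 (potassium sodium tartrate)
Reagents that add atoms: none
Why: Reduction of a methyl ester to the primary alcohol with i-Bu2AlH through aldehyde 10; the covalent aluminium alkoxides at O8 and O9 are poor nucleophiles, so silyl migration between O10, O9 and the phenol oxygen, which would blur the distinction between the arms, is not expected.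

Step 7
Reactants: 11 (2S)-3-[(tert-butyldimethylsilyl)oxy]-2-{2-[(tert-butyldimethylsilyl)oxy]-4-methylphenyl}propane-1,2-diol; 12 (S)-2-methylbutanoic acid
Product: 13 (2S)-3-[(tert-butyldimethylsilyl)oxy]-2-{2-[(tert-butyldimethylsilyl)oxy]-4-methylphenyl}-2-hydroxypropyl (2S)-2-methylbutanoate
Conditions: DCC (1.3 equiv), 4-(dimethylamino)pyridine (DMAP, 0.1 equiv), CH2Cl2, 0 °C → rt
Reagents that add atoms: none
Why: Steglich esterification acylates the only primary alcohol while the tertiary benzylic carbinol stays inert at this temperature, and the α-stereocentre of the acid, which carries no acidifying group, should survive carbodiimide activation at 0 °C with little DMAP.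

Step 8
Reactants: 13 (2S)-3-[(tert-butyldimethylsilyl)oxy]-2-{2-[(tert-butyldimethylsilyl)oxy]-4-methylphenyl}-2-hydroxypropyl (2S)-2-methylbutanoate
Product: 14 (2R)-2-{2-[(tert-butyldimethylsilyl)oxy]-4-methylphenyl}-2,3-dihydroxypropyl (2S)-2-methylbutanoate
Conditions: camphorsulfonic acid (0.2 equiv), MeOH–CH2Cl2 1:1, 0 °C; solid NaHCO3, then directly into step 9
Reagents that add atoms: none
Why: Acid-catalysed methanolysis cleaves alkyl silyl ethers faster than aryl silyl ethers because the alkyl ether oxygen is the more basic, so the primary TBS ether should go and the phenol TBS ether stay, and the acidic medium also holds back acyl migration from O9 to O10, which would invert C8.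

Step 9
Reactants: 14 (2R)-2-{2-[(tert-butyldimethylsilyl)oxy]-4-methylphenyl}-2,3-dihydroxypropyl (2S)-2-methylbutanoate; 15 isobutyric anhydride
Product: 16 (2R)-2-{2-[(tert-butyldimethylsilyl)oxy]-4-methylphenyl}-2-hydroxy-3-[(2-methylpropanoyl)oxy]propyl (2S)-2-methylbutanoate
Conditions: pyridine (3 equiv), DMAP (0.05 equiv), CH2Cl2, 0 °C
Reagents that add atoms: none
Why: DMAP-catalysed acylation with the anhydride esterifies the primary alcohol quickly at 0 °C while the tertiary carbinol and the silylated phenol do not react, and prompt acylation fixes the acyl pattern of the two arms.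

Step 10
Reactants: 16 (2R)-2-{2-[(tert-butyldimethylsilyl)oxy]-4-methylphenyl}-2-hydroxy-3-[(2-methylpropanoyl)oxy]propyl (2S)-2-methylbutanoate
Product: 17 (2R)-2-hydroxy-2-(2-hydroxy-4-methylphenyl)-3-[(2-methylpropanoyl)oxy]propyl (2S)-2-methylbutanoate
Conditions: Bu4NF (1.1 equiv), AcOH (1.2 equiv), THF, 0 °C
Reagents that add atoms: none
Why: Fluoride cleavage of an aryl silyl ether is fast at 0 °C, and buffering Bu4NF with acetic acid keeps the phenol protonated so that neither ester should be cleaved or shifted to the phenol or to O8.

**Compound list**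
1 | 4-hydroxy-7-methylcoumarin (4-hydroxy-7-methyl-2H-chromen-2-one) | Cc1ccc2c(O)cc(=O)oc2c1 | starting material
2 | 3-diazo-7-methylchromane-2,4-dione | Cc1ccc2c(c1)OC(=O)C(=[N+]=[N-])C2=O | intermediate
3 | 7-methylchromane-2,3,4-trione | Cc1ccc2c(c1)OC(=O)C(=O)C2=O | intermediate
4 | methanol | CO | starting material
5 | 3-hydroxy-3-methoxy-7-methylchromane-2,4-dione (C3 hemiketal, configuration at C3 not fixed) | COC1(O)C(=O)Oc2cc(C)ccc2C1=O | intermediate (not isolated)
6 | methyl (3S)-3-hydroxy-6-methyl-2-oxo-2,3-dihydro-1-benzofuran-3-carboxylate | COC(=O)[C@]1(O)C(=O)Oc2cc(C)ccc21 | intermediate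
7 | methyl (2R)-2-hydroxy-2-(2-hydroxy-4-methylphenyl)-3-oxopropanoate | COC(=O)[C@](O)(C=O)c1ccc(C)cc1O | intermediate (not isolated)
8 | methyl (2R)-2,3-dihydroxy-2-(2-hydroxy-4-methylphenyl)propanoate | COC(=O)[C@](O)(CO)c1ccc(C)cc1O | intermediate
9 | methyl (2R)-3-[(tert-butyldimethylsilyl)oxy]-2-{2-[(tert-butyldimethylsilyl)oxy]-4-methylphenyl}-2-hydroxypropanoate | COC(=O)[C@](O)(CO[Si](C)(C)C(C)(C)C)c1ccc(C)cc1O[Si](C)(C)C(C)(C)C | intermediate
10 | (2R)-3-[(tert-butyldimethylsilyl)oxy]-2-{2-[(tert-butyldimethylsilyl)oxy]-4-methylphenyl}-2-hydroxypropanal | O=C[C@](O)(CO[Si](C)(C)C(C)(C)C)c1ccc(C)cc1O[Si](C)(C)C(C)(C)C | intermediate (not isolated)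
11 | (2S)-3-[(tert-butyldimethylsilyl)oxy]-2-{2-[(tert-butyldimethylsilyl)oxy]-4-methylphenyl}propane-1,2-diol | OC[C@](O)(CO[Si](C)(C)C(C)(C)C)c1ccc(C)cc1O[Si](C)(C)C(C)(C)C | intermediate
12 | (S)-2-methylbutanoic acid | CC[C@H](C)C(=O)O | starting material
13 | (2S)-3-[(tert-butyldimethylsilyl)oxy]-2-{2-[(tert-butyldimethylsilyl)oxy]-4-methylphenyl}-2-hydroxypropyl (2S)-2-methylbutanoate | CC[C@H](C)C(=O)OC[C@](O)(CO[Si](C)(C)C(C)(C)C)c1ccc(C)cc1O[Si](C)(C)C(C)(C)C | intermediate
14 | (2R)-2-{2-[(tert-butyldimethylsilyl)oxy]-4-methylphenyl}-2,3-dihydroxypropyl (2S)-2-methylbutanoate | CC[C@H](C)C(=O)OC[C@](O)(CO)c1ccc(C)cc1O[Si](C)(C)C(C)(C)C | intermediate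
15 | isobutyric anhydride | CC(C)C(=O)OC(=O)C(C)C | starting material
16 | (2R)-2-{2-[(tert-butyldimethylsilyl)oxy]-4-methylphenyl}-2-hydroxy-3-[(2-methylpropanoyl)oxy]propyl (2S)-2-methylbutanoate | CC[C@H](C)C(=O)OC[C@](O)(COC(=O)C(C)C)c1ccc(C)cc1O[Si](C)(C)C(C)(C)C | intermediate
17 | (2R)-2-hydroxy-2-(2-hydroxy-4-methylphenyl)-3-[(2-methylpropanoyl)oxy]propyl (2S)-2-methylbutanoate | CC[C@H](C)C(=O)OC[C@](O)(COC(=O)C(C)C)c1ccc(C)cc1O | target

Total steps: 10. Longest linear sequence: 10 steps (1 to 17).

**Steps most likely to fail**

Step 3. Methanolysis of the aryl lactone may outrun the 1,2-shift, or a catalyst-free background shift may compete, so that the ring-contracted ester forms with low enantiomeric purity or drains into the achiral diester. The fallback leaves the route at 3, rejoins it at 16, and sets C8 by enzymatic desymmetrisation instead.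
- 3 is stirred in excess methanol with catalytic Cu(OTf)2 and no chiral ligand. Lactone methanolysis and the known benzilic ester rearrangement of the acyclic 2,3-diketo ester should end in achiral dimethyl 2-hydroxy-2-(2-hydroxy-4-methylphenyl)propanedioate F1.
- The phenol is silylated (TBSCl, imidazole, DMF) to dimethyl 2-{2-[(tert-butyldimethylsilyl)oxy]-4-methylphenyl}-2-hydroxypropanedioate F2.
- Both esters are reduced with i-Bu2AlH to the prochiral 2-{2-[(tert-butyldimethylsilyl)oxy]-4-methylphenyl}propane-1,2,3-triol F3.
- A lipase (Burkholderia cepacia lipase or Candida antarctica lipase B, chosen by screening for the required enantiotopic preference) transfers one isobutyryl group from 15 in t-BuOMe, giving (2S)-2-{2-[(tert-butyldimethylsilyl)oxy]-4-methylphenyl}-2,3-dihydroxypropyl 2-methylpropanoate F4.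
- Steglich esterification of F4 with 12 gives 16.

Step 4. The phenoxide freed by the first reduction may close onto the methyl ester, and the new lactone would then be reduced again to an achiral triol; methoxide released on the way may open unreacted 6 and erode the enantiomeric purity. The fallback sets out from 6 and returns at 8.
- LiAlH(O-t-Bu)3 in THF at −40 °C reduces aryl esters but not alkyl esters and should stop at the aluminium hemiacetal. Work-up gives the lactol methyl (3R)-2,3-dihydroxy-6-methyl-2,3-dihydro-1-benzofuran-3-carboxylate F5 (both C2 epimers), in which the phenol oxygen is still tied up.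
- F5 is reduced through its ring-opened form 7 with NaBH(OAc)3 in AcOH–MeCN at 0 °C, an acidic medium in which neither phenoxide nor methoxide is present, to give 8.

Step 8. Discrimination between the alkyl and the aryl silyl ether may be incomplete, and in the freed mono-ester the acyl group may migrate from O9 to O10 (directly or over O8), which would invert C8 and show as the C8-epimeric diester after step 9. The fallback leaves at 13 and rejoins at 17.
- Both silyl ethers are removed together with Bu4NF/AcOH (THF, 0 °C) to give (2R)-2,3-dihydroxy-2-(2-hydroxy-4-methylphenyl)propyl (2S)-2-methylbutanoate F6.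
- F6 is acylated at once with excess 15 (pyridine, DMAP) at the primary alcohol and at the phenol, giving (2R)-2-hydroxy-3-[(2-methylpropanoyl)oxy]-2-{4-methyl-2-[(2-methylpropanoyl)oxy]phenyl}propyl (2S)-2-methylbutanoate F7.
- Pyrrolidine (CH2Cl2, 0 °C) cleaves only the aryl isobutyrate by aminolysis, the alkyl esters being inert to amines at this temperature, and frees 17.

**Further compounds**
F1 | step 3 | dimethyl 2-hydroxy-2-(2-hydroxy-4-methylphenyl)propanedioate | COC(=O)C(O)(C(=O)OC)c1ccc(C)cc1O
F2 | step 3 | dimethyl 2-{2-[(tert-butyldimethylsilyl)oxy]-4-methylphenyl}-2-hydroxypropanedioate | COC(=O)C(O)(C(=O)OC)c1ccc(C)cc1O[Si](C)(C)C(C)(C)C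
F3 | step 3 | 2-{2-[(tert-butyldimethylsilyl)oxy]-4-methylphenyl}propane-1,2,3-triol | OCC(O)(CO)c1ccc(C)cc1O[Si](C)(C)C(C)(C)C
F4 | step 3 | (2S)-2-{2-[(tert-butyldimethylsilyl)oxy]-4-methylphenyl}-2,3-dihydroxypropyl 2-methylpropanoate | CC(C)C(=O)OC[C@@](O)(CO)c1ccc(C)cc1O[Si](C)(C)C(C)(C)C
F5 | step 4 | methyl (3R)-2,3-dihydroxy-6-methyl-2,3-dihydro-1-benzofuran-3-carboxylate (both C2 epimers) | COC(=O)[C@]1(O)C(O)Oc2cc(C)ccc21
F6 | step 8 | (2R)-2,3-dihydroxy-2-(2-hydroxy-4-methylphenyl)propyl (2S)-2-methylbutanoate | CC[C@H](C)C(=O)OC[C@](O)(CO)c1ccc(C)cc1O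
F7 | step 8 | (2R)-2-hydroxy-3-[(2-methylpropanoyl)oxy]-2-{4-methyl-2-[(2-methylpropanoyl)oxy]phenyl}propyl (2S)-2-methylbutanoate | CC[C@H](C)C(=O)OC[C@](O)(COC(=O)C(C)C)c1ccc(C)cc1OC(=O)C(C)C
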